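**Plan**

1. Retrosynthesis (labdane numbering C1–C20 for the diterpenoid part): cut the acetate and the C15 glyceride ester, then C1–C2 and C9–C10 of the decalin in one event, then C8=C9 (Wittig). This leaves an acyclic C13 alkynyl ketone from (R)-limonene and a C7 ylide from (R)-citronellic acid.
2. Forward: limonene oxide is cleaved, gem-dimethylated at C4 and homologated to the C3≡C2 alkyne; a Wittig reaction joins the side chain; one gold-catalysed cascade closes ring A (C1–C2) and then ring B (C9–C10); the olefin is moved to C8=C9, C2=C3 is hydrogenated, and the glyceride is built from solketal.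
3. Enabling feature: in the cascade substrate the alkyne C2≡C3 and the isopropenyl unit C10(=C1)–C20 stand 1,5 to each other across the quaternary C4. C10, the future ring-fusion quaternary carbon, sits next to C5, which already carries the C6–C7–C8=C9 arm, so closing ring A at C1–C2 creates the C10 cation exactly where ring B must close.
4. Stereochemistry: C5 is bought with (R)-limonene and relays to C10 in the cascade (trans ring fusion); C13 comes from (R)-citronellic acid; the glycerol carbinol comes from (S)-solketal. The olefin geometry at C8=C9 and the transient C9 centre are erased when the tetrasubstituted olefin is set.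

Key step: step 10

Remark (assumption): (+)-limonene oxide is used as the commercial cis/trans mixture because both epoxides converge in step 1; (R)-citronellic acid and (S)-solketal are taken as commercial.

**Route**

Step 1
Reactants: 1 (+)-limonene oxide [(4R)-limonene 1,2-epoxide, cis/trans mixture]
Product: 2 (3R)-6-oxo-3-(prop-1-en-2-yl)heptanal
Conditions: H5IO6, THF/H2O, 0 °C → rt
Reagents that add atoms: water, O
Why: Acidic periodate hydrolyses both epoxide diastereomers to the 1,2-diol and cleaves it in the same flask (glycol cleavage) while the 1,1-disubstituted olefin is inert, so the carbon bearing the isopropenyl group survives unchanged as the future C5.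

Step 2
Reactants: 2 (3R)-6-oxo-3-(prop-1-en-2-yl)heptanal
Product: 3 (3R)-6-oxo-3-(prop-1-en-2-yl)heptanoic acid
Conditions: NaClO2, NaH2PO4, 2-methylbut-2-ene, t-BuOH/H2O, 0 °C → rt
Reagents that add atoms: sodium chlorite, [Na+].[O-]Cl=O
Why: Pinnick oxidation converts only the aldehyde, and the olefin scavenger removes hypochlorous acid so that the isopropenyl group and the methyl ketone should survive.

Step 3
Reactants: 3 (3R)-6-oxo-3-(prop-1-en-2-yl)heptanoic acid
Product: 4 methyl (3R)-6,6-dimethoxy-3-(prop-1-en-2-yl)heptanoate
Conditions: HC(OMe)3, MeOH, p-TsOH·H2O (cat.), 40 °C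
Reagents that add atoms: trimethyl orthoformate, COC(OC)OC; methanol, CO
Why: Acid-catalysed Fischer esterification and dimethyl ketal formation, both driven by the orthoformate as water scavenger, should mask the ketone for the enolate and hydride steps, the catalytic acid being too weak to add methanol to the isopropenyl group.

Step 4
Reactants: 4 methyl (3R)-6,6-dimethoxy-3-(prop-1-en-2-yl)heptanoate
Product: 6 methyl (3S)-6,6-dimethoxy-2,2-dimethyl-3-(prop-1-en-2-yl)heptanoate, via α-monomethyl ester 5 (not isolated)
Conditions: LDA (1.05 equiv), THF, −78 °C, then MeI, → 0 °C; recool, LDA (1.3 equiv), DMPU, −78 °C, then MeI, → rt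
Reagents that add atoms: iodomethane, CI
Why: Two successive ester lithium enolate C-methylations (the second on the tetrasubstituted enolate, helped by DMPU) build the quaternary C4, and the adjacent stereocentre is β to the ester and cannot epimerise.

Step 5
Reactants: 6 methyl (3S)-6,6-dimethoxy-2,2-dimethyl-3-(prop-1-en-2-yl)heptanoate
Product: 9 (5S)-6,6-dimethyl-5-(prop-1-en-2-yl)oct-7-yn-2-one, via aldehyde 7 (not isolated), via alkynyl ketal 8 (not isolated)
Conditions: DIBAL-H (1.1 equiv), CH2Cl2, −78 °C; then MeOH, K2CO3, dimethyl (1-diazo-2-oxopropyl)phosphonate, −78 °C → rt; then 1 M HCl, THF, rt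
Reagents that add atoms: dimethyl (1-diazo-2-oxopropyl)phosphonate, COP(=O)(OC)C(=[N+]=[N-])C(C)=O; water, O
Why: At −78 °C the hindered ester should stop at the aluminium hemiacetal, methanol releases the non-enolisable aldehyde 7, the Ohira–Bestmann (Seyferth–Gilbert) homologation adds C2 as the terminal alkyne, and the dilute acid of the work-up hydrolyses the dimethyl ketal.

Step 6
Reactants: 10 (R)-citronellic acid [(3R)-3,7-dimethyloct-6-enoic acid]
Product: 11 (3R)-6-hydroxy-3-methylhexanoic acid
Conditions: O3, CH2Cl2/MeOH, −78 °C; then NaBH4, −78 °C → rt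
Reagents that add atoms: ozone, [O-][O+]=O
Why: Ozonolysis cleaves the only olefin and borohydride reduces the ozonide to the primary alcohol without touching the carboxylate (reductive ozonolysis), so the chiral-pool methyl centre (the future C13) is carried unchanged.

Step 7
Reactants: 11 (3R)-6-hydroxy-3-methylhexanoic acid
Product: 12 (3R)-6-bromo-3-methylhexanoic acid
Conditions: 48% aq. HBr, conc. H2SO4, 100 °C
Reagents that add atoms: hydrogen bromide, Br
Why: Bromide displaces the protonated primary hydroxyl (or opens any seven-membered lactone formed) by SN2 substitution, and the remote stereocentre is not involved.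

Step 8
Reactants: 12 (3R)-6-bromo-3-methylhexanoic acid
Product: 13 [(4R)-5-carboxy-4-methylpentyl]triphenylphosphonium bromide
Conditions: PPh3, MeCN, reflux
Reagents that add atoms: triphenylphosphine, c1ccc(cc1)P(c1ccccc1)c1ccccc1
Why: SN2 quaternisation of triphenylphosphine by the primary bromide (phosphonium salt formation).

Step 9
Reactants: 9 (5S)-6,6-dimethyl-5-(prop-1-en-2-yl)oct-7-yn-2-one; 13 [(4R)-5-carboxy-4-methylpentyl]triphenylphosphonium bromide
Product: 15 (3R,10S)-3,7,11,11-tetramethyl-10-(prop-1-en-2-yl)tridec-6-en-12-ynoic acid (6E/6Z mixture), via ylide 14 (not isolated)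
Conditions: 13 (1.3 equiv), KHMDS (2.0 equiv per 13), THF, 0 °C; then 9, rt → 45 °C; dilute HCl work-up
Reagents that add atoms: none
Why: Wittig olefination of the methyl ketone with the non-stabilised ylide, whose carboxylate is inert as the potassium salt and whose basicity is below that needed to remove the alkyne proton, forms C8=C9 as an E/Z mixture that needs no separation because C9 ends sp2 in the target.

Step 10
Reactants: 15 (3R,10S)-3,7,11,11-tetramethyl-10-(prop-1-en-2-yl)tridec-6-en-12-ynoic acid
Product: 16 (5R,9R,10S,13R)-labda-2,8(17)-dien-15-oic acid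
Conditions: [(2-biphenylyl)(t-Bu)2P]Au(NCMe)SbF6 (5 mol %), CH2Cl2, −20 °C → rt
Reagents that add atoms: none
Why: The cationic monovalent gold complex π-activates the terminal alkyne; C1 (the CH2 of the isopropenyl group) attacks C2 and closes ring A in the 6-endo-dig mode (vinylgold at C3, tertiary cation at C10), C9 of the C8=C9 olefin then attacks C10 and closes ring B in the 6-endo-trig mode, and loss of a proton from the C8 cation and protodeauration at C3 release the catalyst. The closest known reaction type is the gold-catalysed 6-endo-dig cyclisation of 1,5-enynes bearing a 1,1-disubstituted olefin with capture of the tertiary cation by a tethered nucleophile (polyenyne cyclisation); the ring B event is the classical cyclisation of a monocyclofarnesyl-type C10 cation. C10 is controlled by the bought centre C5: the C6–C9 arm sits pseudo-equatorial on ring A and reaches C10 through a chair, so that C9 bonds equatorially and C20 ends axial, anti to H5 (trans ring fusion). C9 is set by the olefin geometry of 15 (C11 equatorial from the E isomer) but is erased in step 11, so the E/Z mixture can be used. The step needs 6-endo-dig closure rather than 5-endo or skeletal-shift pathways and capture of the C10 cation faster than proton loss: the quaternary C4 (no propargylic hydrogen for a 1,2-H shift, gem-dimethyl compression), the tertiary character of C10 and the trisubstituted C8=C9 nucleophile held five atoms away should secure both. Proton loss from C8 is not expected to be regioselective, so 16 should be accompanied by its C7=C8 and C8=C9 isomers, all of which step 11 converges.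

Step 11
Reactants: 16 (5R,9R,10S,13R)-labda-2,8(17)-dien-15-oic acid (as obtained, with its C8 olefin isomers)
Product: 17 (5R,10R,13R)-labda-2,8-dien-15-oic acid
Conditions: I2 (10 mol %), benzene, 80 °C; then AgNO3–SiO2 chromatography
Reagents that add atoms: none
Why: Hydrogen iodide formed from iodine reversibly protonates the 1,1-disubstituted and trisubstituted C8 olefins to the common tertiary C8 cation and should funnel them to the tetrasubstituted C8=C9 olefin, the thermodynamic position in 9-alkyl labdanes (acid-catalysed olefin isomerisation, as in the iodine dehydration of labdan-8-ols), while the C2=C3 olefin, which could only give a secondary cation, is expected to stay.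

Step 12
Reactants: 17 (5R,10R,13R)-labda-2,8-dien-15-oic acid
Product: 18 (5R,10R,13R)-labd-8-en-15-oic acid (ent-labd-8-en-15-oic acid)
Conditions: H2 (1 atm), 5% Pd/C, EtOAc, rt
Reagents that add atoms: none
Why: Heterogeneous catalytic hydrogenation should saturate the cis-disubstituted C2=C3 olefin, the helper left by the alkyne, while the hindered tetrasubstituted C8=C9 olefin does not react under these conditions, and no stereocentre is formed.

Step 13
Reactants: 18 (5R,10R,13R)-labd-8-en-15-oic acid; 19 (S)-solketal {[(4S)-2,2-dimethyl-1,3-dioxolan-4-yl]methanol}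
Product: 20 [(4R)-2,2-dimethyl-1,3-dioxolan-4-yl]methyl (5R,10R,13R)-labd-8-en-15-oate
Conditions: EDC·HCl, DMAP (cat.), CH2Cl2, 0 °C → rt
Reagents that add atoms: none
Why: Steglich esterification (carbodiimide activation, DMAP acyl transfer) of the unhindered acid with the primary hydroxyl of 19 brings in the glycerol stereocentre from the chiral pool.

Step 14
Reactants: 20 [(4R)-2,2-dimethyl-1,3-dioxolan-4-yl]methyl (5R,10R,13R)-labd-8-en-15-oate
Product: 21 (2R)-2,3-dihydroxypropyl (5R,10R,13R)-labd-8-en-15-oate
Conditions: AcOH/H2O (4:1), 45 °C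
Reagents that add atoms: none
Why: Mild aqueous acid hydrolyses the isopropylidene acetal much faster than the ester and is too weak to move the C8=C9 olefin, and the low temperature limits 1→2 acyl migration (acetal hydrolysis).

Step 15
Reactants: 21 (2R)-2,3-dihydroxypropyl (5R,10R,13R)-labd-8-en-15-oate
Product: 22 (2R)-3-acetoxy-2-hydroxypropyl (5R,10R,13R)-labd-8-en-15-oate (target)
Conditions: AcCl (1.05 equiv), 2,4,6-collidine, CH2Cl2, −78 °C
Reagents that add atoms: acetyl chloride, CC(Cl)=O
Why: Acetyl chloride with the hindered base at −78 °C acylates the primary hydroxyl of the 1,2-diol far faster than the secondary one (kinetically selective O-acylation), which leaves the glycerol C2 carbinol free as in the target.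

**Compound list**

1 | (+)-limonene oxide, (4R)-1-methyl-4-(prop-1-en-2-yl)-7-oxabicyclo[4.1.0]heptane, cis/trans mixture | CC(=C)[C@@H]1CCC2(C)OC2C1 | starting material
2 | (3R)-6-oxo-3-(prop-1-en-2-yl)heptanal | O=CC[C@@H](CCC(C)=O)C(C)=C | intermediate
3 | (3R)-6-oxo-3-(prop-1-en-2-yl)heptanoic acid | OC(=O)C[C@@H](CCC(C)=O)C(C)=C | intermediate
4 | methyl (3R)-6,6-dimethoxy-3-(prop-1-en-2-yl)heptanoate | COC(=O)C[C@@H](CCC(C)(OC)OC)C(C)=C | intermediate
5 | methyl (3R)-6,6-dimethoxy-2-methyl-3-(prop-1-en-2-yl)heptanoate, C2 epimers | COC(=O)C(C)[C@@H](CCC(C)(OC)OC)C(C)=C | intermediate (not isolated)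
6 | methyl (3S)-6,6-dimethoxy-2,2-dimethyl-3-(prop-1-en-2-yl)heptanoate | COC(=O)C(C)(C)[C@@H](CCC(C)(OC)OC)C(C)=C | intermediate
7 | (3S)-6,6-dimethoxy-2,2-dimethyl-3-(prop-1-en-2-yl)heptanal | O=CC(C)(C)[C@@H](CCC(C)(OC)OC)C(C)=C | intermediate (not isolated)
8 | (4S)-7,7-dimethoxy-3,3-dimethyl-4-(prop-1-en-2-yl)oct-1-yne | C#CC(C)(C)[C@@H](CCC(C)(OC)OC)C(C)=C | intermediate (not isolated)
9 | (5S)-6,6-dimethyl-5-(prop-1-en-2-yl)oct-7-yn-2-one | C#CC(C)(C)[C@@H](CCC(C)=O)C(C)=C | intermediate
10 | (R)-citronellic acid, (3R)-3,7-dimethyloct-6-enoic acid | OC(=O)C[C@H](C)CCC=C(C)C | starting material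
11 | (3R)-6-hydroxy-3-methylhexanoic acid | OC(=O)C[C@H](C)CCCO | intermediate
12 | (3R)-6-bromo-3-methylhexanoic acid | OC(=O)C[C@H](C)CCCBr | intermediate
13 | [(4R)-5-carboxy-4-methylpentyl]triphenylphosphonium bromide | OC(=O)C[C@H](C)CCC[P+](c1ccccc1)(c1ccccc1)c1ccccc1.[Br-] | intermediate
14 | potassium (3R)-3-methyl-6-(triphenyl-λ5-phosphanylidene)hexanoate | [K+].[O-]C(=O)C[C@H](C)CCC=P(c1ccccc1)(c1ccccc1)c1ccccc1 | intermediate (not isolated)
15 | (3R,10S)-3,7,11,11-tetramethyl-10-(prop-1-en-2-yl)tridec-6-en-12-ynoic acid, 6E/6Z mixture | C#CC(C)(C)[C@@H](CCC(C)=CCC[C@@H](C)CC(O)=O)C(C)=C | intermediate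
16 | (5R,9R,10S,13R)-labda-2,8(17)-dien-15-oic acid; (3R)-3-methyl-5-[(1R,4aR,8aS)-5,5,8a-trimethyl-2-methylidene-1,2,3,4,4a,5,8,8a-octahydronaphthalen-1-yl]pentanoic acid | OC(=O)C[C@H](C)CC[C@@H]1C(=C)CC[C@@H]2C(C)(C)C=CC[C@@]12C | intermediate
17 | (5R,10R,13R)-labda-2,8-dien-15-oic acid; (3R)-3-methyl-5-[(4aR,8aR)-2,5,5,8a-tetramethyl-3,4,4a,5,8,8a-hexahydronaphthalen-1-yl]pentanoic acid | OC(=O)C[C@H](C)CCC1=C(C)CC[C@@H]2C(C)(C)C=CC[C@@]12C | intermediate
18 | (5R,10R,13R)-labd-8-en-15-oic acid; (3R)-3-methyl-5-[(4aR,8aR)-2,5,5,8a-tetramethyl-3,4,4a,5,6,7,8,8a-octahydronaphthalen-1-yl]pentanoic acid | OC(=O)C[C@H](C)CCC1=C(C)CC[C@@H]2C(C)(C)CCC[C@@]12C | intermediate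
19 | (S)-solketal, [(4S)-2,2-dimethyl-1,3-dioxolan-4-yl]methanol | CC1(C)OC[C@H](CO)O1 | starting material
20 | [(4R)-2,2-dimethyl-1,3-dioxolan-4-yl]methyl (5R,10R,13R)-labd-8-en-15-oate | CC1(C)OC[C@H](COC(=O)C[C@H](C)CCC2=C(C)CC[C@@H]3C(C)(C)CCC[C@@]23C)O1 | intermediate
21 | (2R)-2,3-dihydroxypropyl (5R,10R,13R)-labd-8-en-15-oate | OC[C@@H](O)COC(=O)C[C@H](C)CCC1=C(C)CC[C@@H]2C(C)(C)CCC[C@@]12C | intermediate
22 | (2R)-3-acetoxy-2-hydroxypropyl (3R)-3-methyl-5-[(4aR,8aR)-2,5,5,8a-tetramethyl-3,4,4a,5,6,7,8,8a-octahydronaphthalen-1-yl]pentanoate | CC(=O)OC[C@@H](O)COC(=O)C[C@H](C)CCC1=C(C)CC[C@@H]2C(C)(C)CCC[C@@]12C | target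

**Step count and risks**

Total step count: 15. Longest linear sequence: 12 (steps 1–5 and 9–15, from 1); steps 6–8 make the ylide precursor 13.

Steps most likely to fail:

1. Step 10. The C10 cation may lose a proton, or take a hydride from C5, before C9 reaches it, so that the cascade stops after ring A. The fallback sets out from 15 and comes back at 16. It separates the two ring closures: the gold step is taken only as the 1,5-enyne cycloisomerisation, whose product after proton loss from C20 is (3R)-9-[(1S)-6,6-dimethyl-2-methylidenecyclohex-4-en-1-yl]-3,7-dimethylnon-6-enoic acid F1. Ring B is then closed in a separate proton-initiated cation–olefin cyclisation (ClSO3H, 2-nitropropane, −78 °C), the established way of turning monocyclofarnesyl-type acids into decalins. Protonation of the C10=C20 olefin regenerates the C10 cation under conditions where proton loss is reversible, so the material should funnel to the bicyclic olefin mixture around 16, which rejoins the route at step 11.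

2. Step 11. The acid equilibration may stall with the trisubstituted C7=C8 isomer left in the mixture, or the C8 cation may undergo 1,2-shifts (hydride from C9, then methyl from C10) that lead out of the labdane skeleton. The fallback sets out from 16 and comes back at 18. It uses no protic acid and merges steps 11 and 12: the olefin mixture is stirred under H2 over Pd/C in ethanol, where palladium hydride insertion–elimination should walk the exocyclic and C7=C8 olefins into the tetrasubstituted C8=C9 position, which no longer binds to the metal, while C2=C3 is saturated. Material that is reduced instead of isomerised lacks an olefin and is removed on AgNO3–SiO2. No new compound is made (none, F0).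

3. Step 5. The hindered ester may be over-reduced to the alcohol or left unreduced at the hydride stage, which spoils the one-flask homologation. The fallback sets out from 6 and comes back at 9. It goes through isolated stages and a different alkyne synthesis: LiAlH4 (THF, 0 °C) gives (3S)-6,6-dimethoxy-2,2-dimethyl-3-(prop-1-en-2-yl)heptan-1-ol F2; Swern oxidation gives aldehyde 7; CBr4/PPh3 (CH2Cl2, 0 °C, with Et3N) gives (4S)-1,1-dibromo-7,7-dimethoxy-3,3-dimethyl-4-(prop-1-en-2-yl)oct-1-ene F3; n-BuLi (2.1 equiv, THF, −78 °C, Corey–Fuchs) gives alkyne 8, and 1 M HCl in THF releases ketone 9.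

Further compounds

F1 | step 10 | (3R)-9-[(1S)-6,6-dimethyl-2-methylidenecyclohex-4-en-1-yl]-3,7-dimethylnon-6-enoic acid (6E/6Z) | C=C1CC=CC(C)(C)[C@H]1CCC(C)=CCC[C@@H](C)CC(O)=O
F0 | step 11 | none | none
F2 | step 5 | (3S)-6,6-dimethoxy-2,2-dimethyl-3-(prop-1-en-2-yl)heptan-1-ol | OCC(C)(C)[C@@H](CCC(C)(OC)OC)C(C)=C
F3 | step 5 | (4S)-1,1-dibromo-7,7-dimethoxy-3,3-dimethyl-4-(prop-1-en-2-yl)oct-1-ene | BrC(Br)=CC(C)(C)[C@@H](CCC(C)(OC)OC)C(C)=C
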